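**Retrosynthetic overview**

1. Both ArCH2–C(ring) bonds are cut first, as retro-Michael additions to methylidene triones released from Mannich bases. This gives butyrylphloroglucinol (ring B), butyrylfilicinic acid (ring A) and propionylfilicinic acid (ring C); ring A is attached first, ring C last.
2. Both acylfilicinic acids go back to filicinic acid by C-acylation, and filicinic acid to its bis(ethyl enol ether), 3,5-diethoxy-6,6-dimethylcyclohexa-2,4-dien-1-one.
3. That six-membered ring (all six carbons of ring C, and likewise of ring A) comes from a two-carbon ring expansion of a cyclobutenone. 3-Ethoxy-4,4-dimethylcyclobutenone and ethoxyacetylene react through vinylketene [2+2], 4π opening of the 4-alkenylcyclobutenone and 6π closure. Formally this is a polyketide-like cotrimerisation of dimethylketene with two ketene equivalents.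
4. Enabling feature: in ring C the quaternary CMe2 carbon lies between two oxygen-bearing carbons, and oxygen sits on alternate ring atoms (C1, C3, C5). CMe2 is the terminus of the dienylketene and blocks aromatisation; the three C–O carbons are one ketene carbonyl and two ynol-ether carbons.
5. Ring order: four-membered ring (step 1), then the six-membered filicinic ring (step 2, used for rings C and A); aromatic ring B is bought as phloroglucinol.

Key step: step 2

Remark: the target is achiral, so no stereocentre has to be set. All β-triketone and acylphloroglucinol units are written as one enol tautomer, and tautomers are treated as the same compound.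

**Step 1**
Reactants: 1 isobutyryl chloride (2-methylpropanoyl chloride); 2 ethoxyacetylene (ethoxyethyne)
Product: 4 3-ethoxy-4,4-dimethylcyclobut-2-en-1-one, via dimethylketene 3 (not isolated)
Conditions: Et3N, Et2O, 0 °C to rt (slow addition of 1 to 2 and Et3N)
Reagents that add atoms: none
Why: Dehydrochlorination should give dimethylketene, which undergoes the thermal ketene–alkyne [2+2] cycloaddition with the ynol ether, the nucleophilic CH terminus of 2 bonding to the ketene carbonyl carbon so that OEt ends up at C3 next to CMe2.

**Step 2**
Reactants: 4 3-ethoxy-4,4-dimethylcyclobut-2-en-1-one; 2 ethoxyacetylene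
Product: 8 3,5-diethoxy-6,6-dimethylcyclohexa-2,4-dien-1-one, via vinylketene 5 (not isolated), via 4-alkenylcyclobutenone 6 (not isolated), via dienylketene 7 (not isolated)
Conditions: 2 (3 equiv), PhMe, sealed tube, 95 °C
Reagents that add atoms: none
Why: Heating should open 4 reversibly (4π-electrocyclic) to vinylketene 5, whose ketene C=C adds the ynol ether in a regiospecific [2+2] (CH terminus of 2 to the ketene carbonyl carbon) to give the 4-alkenylcyclobutenone 6; 6 then opens (4π) to dienylketene 7, which closes by thermal disrotatory 6π-electrocyclisation between the ketene carbon and the CMe2 terminus, so that the four-membered ring of 6 is enlarged by two carbon atoms to the six-membered ring of 8. The closest known reaction type is the Danheiser vinylketene–alkyne benzannulation of cyclobutenones with alkoxyalkynes, together with the thermal closure of dienylketenes to 6,6-disubstituted cyclohexa-2,4-dienones known as the reverse of the Barton–Quinkert photo-opening. Because the ring-closing terminus is the quaternary CMe2 carbon, tautomerisation to a phenol is impossible and the sequence should stop at the blocked dienone, which is filicinic acid as its bis(ethyl enol ether). No stereocentre is formed (6 is a racemic transient, 8 is achiral). The step needs regioselectivity in the [2+2] (secured by the polarisation of the ynol ether, which places its OEt at C3 while the OEt brought in by 4 ends at C5), the dienylketene geometry with the alkenyl group cis to the ketene arm (secured by the reversibility of the 4π opening, only the cis isomer being drained by cyclisation), and capture of 5 by 2 faster than 1,5-hydrogen shift or ketene dimerisation (secured by excess 2 and the low stationary concentration of 5).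

**Step 3**
Reactants: 8 3,5-diethoxy-6,6-dimethylcyclohexa-2,4-dien-1-one
Product: 9 filicinic acid (3,5-dihydroxy-4,4-dimethylcyclohexa-2,5-dien-1-one; enol form of 2,2-dimethylcyclohexane-1,3,5-trione)
Conditions: 2 M HCl (aq), THF, 50 °C
Reagents that add atoms: water, O
Why: Acid hydrolysis of the vinylogous ester and the dienol ether should liberate the acid-stable cyclic trione in its enol form.

**Step 4**
Reactants: 9 filicinic acid; 10 butyryl chloride (butanoyl chloride)
Product: 11 butyrylfilicinic acid (2-butanoyl-3,5-dihydroxy-4,4-dimethylcyclohexa-2,5-dien-1-one)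
Conditions: AlCl3, PhNO2, rt to 50 °C; then ice, 1 M HCl
Reagents that add atoms: none
Why: Friedel–Crafts-type C-acylation of the enolised trione at one of its two equivalent nucleophilic ring carbons should stop at the mono-acyl stage because the AlCl3-chelated β-triketone product is deactivated, any O-acyl enol ester rearranging to carbon under the Lewis acid (Fries-type).

**Step 5**
Reactants: 9 filicinic acid; 12 propionyl chloride (propanoyl chloride)
Product: 13 propionylfilicinic acid (3,5-dihydroxy-4,4-dimethyl-2-propanoylcyclohexa-2,5-dien-1-one)
Conditions: AlCl3, PhNO2, rt to 50 °C; then ice, 1 M HCl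
Reagents that add atoms: none
Why: Same Friedel–Crafts-type C-acylation as in step 4, giving the ring C building block from the common ring-expansion product.

**Step 6**
Reactants: 14 phloroglucinol (benzene-1,3,5-triol); 10 butyryl chloride
Product: 15 butyrylphloroglucinol (1-(2,4,6-trihydroxyphenyl)butan-1-one)
Conditions: AlCl3, PhNO2/CH2Cl2, 0 °C to rt; then ice, 1 M HCl
Reagents that add atoms: none
Why: Friedel–Crafts acylation of the electron-rich triol should be mono-selective because the chelated aryl ketone is deactivated towards a second acylation.

**Step 7**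
Reactants: 11 butyrylfilicinic acid
Product: 16 2-butanoyl-6-[(dimethylamino)methyl]-3,5-dihydroxy-4,4-dimethylcyclohexa-2,5-dien-1-one (Mannich base, expected as a zwitterion)
Conditions: CH2(NMe2)2 (1.2 equiv), CH2Cl2, 0 °C to rt
Reagents that add atoms: bis(dimethylamino)methane, CN(C)CN(C)C
Why: The acidic triketone protonates the aminal to an iminium ion that is captured at the only enolic ring CH (Mannich reaction); excess aminal and low temperature should prevent the Mannich base from condensing with unreacted 11.

**Step 8**
Reactants: 16 Mannich base of butyrylfilicinic acid; 15 butyrylphloroglucinol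
Product: 18 2-butanoyl-6-[(3-butanoyl-2,4,6-trihydroxyphenyl)methyl]-3,5-dihydroxy-4,4-dimethylcyclohexa-2,5-dien-1-one, via methylidene trione 17 (not isolated)
Conditions: 15 (3 equiv), 1,4-dioxane, 90 °C; then 1 M HCl wash
Reagents that add atoms: none
Why: Thermal loss of dimethylamine (retro-Mannich, E1cB) should release the methylidene trione, a quinone-methide-like Michael acceptor that is attacked by a free ring carbon of 15 (Michael/Friedel–Crafts alkylation, then rearomatisation); the excess of 15 favours mono-alkylation and 16 cannot self-condense because it has no free ring CH.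

**Step 9**
Reactants: 13 propionylfilicinic acid
Product: 19 6-[(dimethylamino)methyl]-3,5-dihydroxy-4,4-dimethyl-2-propanoylcyclohexa-2,5-dien-1-one (Mannich base)
Conditions: CH2(NMe2)2 (1.2 equiv), CH2Cl2, 0 °C to rt
Reagents that add atoms: bis(dimethylamino)methane, CN(C)CN(C)C
Why: Same Mannich aminomethylation at the single enolic ring CH as in step 7.

**Step 10**
Reactants: 19 Mannich base of propionylfilicinic acid; 18 ring A–CH2–ring B dimer
Product: 21 2-butanoyl-6-({3-butanoyl-5-[(2,4-dihydroxy-3,3-dimethyl-6-oxo-5-propanoylcyclohexa-1,4-dien-1-yl)methyl]-2,4,6-trihydroxyphenyl}methyl)-3,5-dihydroxy-4,4-dimethylcyclohexa-2,5-dien-1-one, via methylidene trione 20 (not isolated)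
Conditions: 1,4-dioxane, 90 °C; then 1 M HCl wash
Reagents that add atoms: none
Why: Retro-Mannich release of the propionyl methylidene trione and Michael/Friedel–Crafts attack by the only remaining nucleophilic CH of 18 (the free position of ring B; ring A is fully substituted) should complete the unsymmetrical trimer without free formaldehyde in the flask.

**Compound list**

1 | isobutyryl chloride | CC(C)C(=O)Cl | starting material
2 | ethoxyacetylene | CCOC#C | starting material
3 | dimethylketene | CC(C)=C=O | intermediate (not isolated)
4 | 3-ethoxy-4,4-dimethylcyclobut-2-en-1-one | CCOC1=CC(=O)C1(C)C | intermediate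
5 | 3-ethoxy-4-methylpenta-1,3-dien-1-one (vinylketene) | CCOC(C=C=O)=C(C)C | intermediate (not isolated)
6 | 3-ethoxy-4-(1-ethoxy-2-methylprop-1-en-1-yl)cyclobut-2-en-1-one (racemic) | CCOC1=CC(=O)C1C(OCC)=C(C)C | intermediate (not isolated)
7 | (3E)-3,5-diethoxy-6-methylhepta-1,3,5-trien-1-one (dienylketene, alkenyl cis to the ketene arm) | O=C=C/C(OCC)=C\C(OCC)=C(C)C | intermediate (not isolated)
8 | 3,5-diethoxy-6,6-dimethylcyclohexa-2,4-dien-1-one | CCOC1=CC(=O)C(C)(C)C(OCC)=C1 | intermediate
9 | filicinic acid (3,5-dihydroxy-4,4-dimethylcyclohexa-2,5-dien-1-one) | CC1(C)C(O)=CC(=O)C=C1O | intermediate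
10 | butyryl chloride | CCCC(=O)Cl | starting material
11 | butyrylfilicinic acid | CCCC(=O)C1=C(O)C(C)(C)C(O)=CC1=O | intermediate
12 | propionyl chloride | CCC(=O)Cl | starting material
13 | propionylfilicinic acid | CCC(=O)C1=C(O)C(C)(C)C(O)=CC1=O | intermediate
14 | phloroglucinol | Oc1cc(O)cc(O)c1 | starting material
15 | butyrylphloroglucinol (1-(2,4,6-trihydroxyphenyl)butan-1-one) | CCCC(=O)c1c(O)cc(O)cc1O | intermediate
16 | 2-butanoyl-6-[(dimethylamino)methyl]-3,5-dihydroxy-4,4-dimethylcyclohexa-2,5-dien-1-one | CCCC(=O)C1=C(O)C(C)(C)C(O)=C(CN(C)C)C1=O | intermediate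
17 | 2-butanoyl-3-hydroxy-4,4-dimethyl-6-methylidenecyclohex-2-ene-1,5-dione | C=C1C(=O)C(C(=O)CCC)=C(O)C(C)(C)C1=O | intermediate (not isolated)
18 | 2-butanoyl-6-[(3-butanoyl-2,4,6-trihydroxyphenyl)methyl]-3,5-dihydroxy-4,4-dimethylcyclohexa-2,5-dien-1-one | CCCC(=O)C1=C(O)C(C)(C)C(O)=C(Cc2c(O)cc(O)c(C(=O)CCC)c2O)C1=O | intermediate
19 | 6-[(dimethylamino)methyl]-3,5-dihydroxy-4,4-dimethyl-2-propanoylcyclohexa-2,5-dien-1-one | CCC(=O)C1=C(O)C(C)(C)C(O)=C(CN(C)C)C1=O | intermediate
20 | 3-hydroxy-4,4-dimethyl-6-methylidene-2-propanoylcyclohex-2-ene-1,5-dione | C=C1C(=O)C(C(=O)CC)=C(O)C(C)(C)C1=O | intermediate (not isolated)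
21 | target trimer: ring B (butyrylphloroglucinol) linked by CH2 to ring A (butyrylfilicinic acid) and by CH2 to ring C (propionylfilicinic acid); achiral | CCCC(=O)C1=C(O)C(C)(C)C(O)=C(Cc2c(O)c(CC3=C(O)C(C)(C)C(O)=C(C(=O)CC)C3=O)c(O)c(C(=O)CCC)c2O)C1=O | target

**Step count and risks**

Total steps: 10. Longest linear sequence: 7 steps (1, 2, 3, 4, 7, 8, 10).

Steps most likely to fail:

1. Step 2. The donor-stabilised cyclobutenone may open too slowly in the temperature window that the ynol ether tolerates (retro-ene loss of ethylene from ethoxyacetylene sets in above about 100 °C), and the vinylketene may be lost by 1,5-hydrogen shift from a methyl group before it is captured. The fallback sets out from 1 and comes back to the route at 8; it keeps the same ring-expanding intermediate but makes the vinylketene cold, by 1,4-dehydrochlorination instead of electrocyclic opening. Compound 1 would be added to the lithium enolate of ethyl acetate (LiN(iPr)2, EtOAc, THF, −78 °C) to give ethyl 4-methyl-3-oxopentanoate F1. HC(OEt)3 with catalytic H2SO4 in EtOH should convert it into ethyl (2E)-3-ethoxy-4-methylpent-2-enoate F2 (the alkene geometry is of no consequence). Saponification (LiOH, aqueous THF, then cold citric acid) would give (2E)-3-ethoxy-4-methylpent-2-enoic acid F3, and (COCl)2 with catalytic DMF in CH2Cl2 would give (2E)-3-ethoxy-4-methylpent-2-enoyl chloride F4. Treatment of F4 with Et3N in the presence of 2 at 0 °C to rt should generate vinylketene 5 and its [2+2] adduct 6. After removal of excess 2, 6 would be warmed alone (PhMe, 80 °C); this alkenyl-substituted cyclobutenone should open far more readily than 4 and close to 8.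

2. Step 10. Under hot, amine-containing conditions the methylene bridges may cleave reversibly by retro-Michael reaction, exchanging the filicinic units and scrambling the product towards symmetrical trimers; attack at the last, hindered aromatic position may also be sluggish. The fallback sets out from 18 and 13 and comes back at 21; it reverses the roles of the partners. Compound 18 would be aminomethylated at the free position of ring B (CH2(NMe2)2, CH2Cl2, rt) to give 2-butanoyl-6-({3-butanoyl-5-[(dimethylamino)methyl]-2,4,6-trihydroxyphenyl}methyl)-3,5-dihydroxy-4,4-dimethylcyclohexa-2,5-dien-1-one F7. Gentle heating of F7 with 13 (1,4-dioxane, 60–70 °C) should release the ring B ortho-quinone methide F8, which is trapped by the strongly nucleophilic enol carbon of 13 at a lower temperature than step 10 needs, leaving less time for bridge exchange; compound 19 is not needed in this variant.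

3. Step 8. The mono-adduct keeps an equally reactive free position, so over-alkylation to the symmetrical bis-adduct and a difficult separation from excess 15 may erode the step. The fallback sets out from 15 and comes back at 18; it uses a temporary bromine block. Compound 15 would be mono-brominated (N-bromosuccinimide, 1.0 equiv, THF, −78 to 0 °C; the first halogen deactivates the ring) to give 1-(3-bromo-2,4,6-trihydroxyphenyl)butan-1-one F5. Coupling of F5 with 16 under the conditions of step 8 (via 17) can only occur at the single free position and should give 2-[(3-bromo-5-butanoyl-2,4,6-trihydroxyphenyl)methyl]-6-butanoyl-3,5-dihydroxy-4,4-dimethylcyclohexa-2,5-dien-1-one F6. Hydrogenolysis of the aryl bromide (H2, Pd/C, NaOAc, MeOH, rt), which the enolised triketone and the chelated aryl ketone should survive, would return 18.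

**Further compounds**

F1 | step 2 | ethyl 4-methyl-3-oxopentanoate | CCOC(=O)CC(=O)C(C)C
F2 | step 2 | ethyl (2E)-3-ethoxy-4-methylpent-2-enoate | CCOC(=O)/C=C(\C(C)C)OCC
F3 | step 2 | (2E)-3-ethoxy-4-methylpent-2-enoic acid | OC(=O)/C=C(\C(C)C)OCC
F4 | step 2 | (2E)-3-ethoxy-4-methylpent-2-enoyl chloride | ClC(=O)/C=C(\C(C)C)OCC
F5 | step 8 | 1-(3-bromo-2,4,6-trihydroxyphenyl)butan-1-one | CCCC(=O)c1c(O)cc(O)c(Br)c1O
F6 | step 8 | 2-[(3-bromo-5-butanoyl-2,4,6-trihydroxyphenyl)methyl]-6-butanoyl-3,5-dihydroxy-4,4-dimethylcyclohexa-2,5-dien-1-one | CCCC(=O)C1=C(O)C(C)(C)C(O)=C(Cc2c(O)c(Br)c(O)c(C(=O)CCC)c2O)C1=O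
F7 | step 10 | 2-butanoyl-6-({3-butanoyl-5-[(dimethylamino)methyl]-2,4,6-trihydroxyphenyl}methyl)-3,5-dihydroxy-4,4-dimethylcyclohexa-2,5-dien-1-one | CCCC(=O)C1=C(O)C(C)(C)C(O)=C(Cc2c(O)c(CN(C)C)c(O)c(C(=O)CCC)c2O)C1=O
F8 | step 10 | ring B ortho-quinone methide of the dimer (not isolated) | C=C1C(=O)C(C(=O)CCC)=C(O)C(CC2=C(O)C(C)(C)C(O)=C(C(=O)CCC)C2=O)=C1O
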